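In my reckoning substrate left far sooner than the activated form: on Tuesday's charge, activation alone gave substrate a half-life of 1.5 s, and ring closure alone gave the activated form 22 s. The activator turns substrate, the limiting reagent, into the activated form. That form closes to ring by itself, or it meets substrate and gives open dimer.

all flasks: activator 1.30 equiv; capture agent 1.00 mM
- Tuesday's: substrate 20 mM; time 40 s; a closed flask charged with all of it at once and left for 40 s
- Saturday's: substrate 20 mM; one stirred flow tank at steady state, fed with the mixture as stated, mean residence time 400 s
- Wednesday's: substrate 20 mM (fed, over 40.0 s); time 40 s; a stirred flask in which substrate is dosed at a steady rate over 40.0 s without added volume, worked up at 40 s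
- Friday's: substrate 20 mM; one stirred flow tank at steady state, fed with the mixture as stated, mean residence time 40 s

- the set-up with the highest share of ring in all that became ring or open dimer or trapped intermediate, at the outlet or at the end ("none" if the first two lie within 2 percentage points) (Tuesday's / Saturday's / Wednesday's / Friday's / none)
- share of ring in all that became ring or open dimer or trapped intermediate, at the outlet or at the end, Tuesday's
- share of ring in all that became ring or open dimer or trapped intermediate, at the outlet or at the end, Saturday's
- share of ring in all that became ring or open dimer or trapped intermediate, at the outlet or at the end, Wednesday's
- share of ring in all that became ring or open dimer or trapped intermediate, at the outlet or at the end, Friday's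

- percent here means substrate units held: one open dimer counts as two
- the stated concentrations are those of everything mixed, before any reaction; amounts are the same in each set-up
- the feed brings no volume worth counting
- run time (Tuesday's): 40 s

    substrate + activated form → open dimer (k1 = 1.7 /M/s)
    activated form → ring (k2 = 0.031 /s)
    activated form → decomposed reagent (k3 = 0.0078 /s)
    substrate + activator → activated form (k4 = 18 /M/s)
    capture agent + activated form → trapped intermediate (k5 = 1.7 /M/s)

I counted every level as a fraction of the substrate charge. Ring closure needs no partner, while open dimer needs substrate and holds two units. So I carried one number, the crossing fraction: the substrate fraction at which ring and open dimer draw substrate units equally fast, which is the ring rate constant over twice the open-dimer rate constant times the charge, 0.456.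

Tuesday's substrate curve fell steeply from the full charge and passed the crossing fraction soon after one half-life. Open dimer led before that point and ring led after it. Tuesday's ring curve then bent slowly, and the run lasted 1.79 ring half-lives.

A steady tank holds one substrate level, not a falling curve. For Saturday's tank I took activator down to its excess, 0.300 of the charge. Activation then balanced the feed at a substrate fraction of 0.0226, far below the crossing fraction. Ring against open dimer came to 95.3%. Counting capture agent at its full charge brought my figure for Saturday's down to 90.5%. I stopped there.

The forecast named Saturday's at 93%, between my two figures, since the long tank “keeps substrate very low and gives the ring time to form”. It put Tuesday's at 78.5%, Wednesday's at 78% and Friday's at 76.8%.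

The simulation gave Saturday's as the best set-up, with 93.0%. Tuesday's gave 79.9%, Wednesday's 81.2% and Friday's 76.5%.

Saturday's reckoned substrate fraction was 0.0496 of the crossing fraction. In Friday's tank activator stood at 9.43 mM, and activation at that level put the substrate fraction at 0.128, about a quarter of the crossing fraction, which made ring against open dimer 78.1%, 74.8% with capture agent at full charge, and Friday's tank stood at 76.5%.

The constants used here were set for the occasion; the rest is arithmetic.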